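**Plan**

- Labels used throughout: C6 = ring ketone carbon, C7 = enone CH, C8 = enone C(CH3), C9 and C5 = bridgeheads next to C8 and C6, C4 = cyclobutane CH, C10 = cyclobutane C(CH3), C3 = CMe2, C2 (OH), C1 (O-angelate), C11 (O-isovalerate); ring S = C4–C5–C6–C7–C8–C9, ring A = C1–C2–C3–C4–C5–C10–C11.
- Retrosynthesis: the esters and the C1/C2 oxygens go back to a C1=C2 alkene and C11–OH; C9–C10 (cyclobutane) is cut to an α′-enolate plus a C10–C11 epoxide; the enone is 1,3-transposed (C8 methyl from MeLi); then C4–C9 and C6–C7 are cut together.
- Enabling feature: ring S is a 3+3 retron (enal C4=C5–C6H=O plus the acetoacetate carbons C9–C8–C7) fused to seven-membered ring A at the α,β-bond of that enal, and ring A with its C3 gem-dimethyl, C10 methyl and C10=C11–C1=C2 diene is eucarvone plus one carbon (C6).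
- Forward order: ring A (eucarvone from carvone) → ring S by an amine-catalysed Michael/aldol (3+3) annulation → cyclobutane by 4-exo epoxide opening → enone transposition → diol, cyclic sulfate, angelate.
- Stereochemistry: C4 from the chiral amine, C5 by protonation (cis fusion), the epoxide face from the ring fusion, C9/C10/C11 from the anti SN2 epoxide opening, C1/C2 from osmylation anti to C11–O and inversion at C1 by angelate.

Key step: step 5

Remark: of the two pseudo-enantiomeric cinchona-derived primary amines, the one that gives the C4 configuration drawn is used in step 5.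

Step 1
Reactants: 1 (R)-(−)-carvone
Product: 2 carvone hydrobromide
Conditions: HBr (33% in AcOH), 0 °C
Reagents that add atoms: hydrogen bromide, Br
Why: Markovnikov hydrobromination of the isolated isopropenyl alkene should give the tertiary bromide while the conjugated alkene stays untouched; no new stereocentre is formed.

Step 2
Reactants: 2 carvone hydrobromide
Product: 4 eucarvone, via car-3-en-2-one 3 (not isolated)
Conditions: KOH, MeOH, reflux
Reagents that add atoms: none
Why: the α′-enolate displaces the tertiary bromide (3-exo-tet enolate alkylation) and the carenone enolate then opens its cyclopropane to the conjugated cycloheptadienone (the classical eucarvone ring expansion); the stereocentre is erased, so either carvone enantiomer serves.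

Step 3
Reactants: 4 eucarvone
Product: 5 eucarvone enol triflate
Conditions: KN(SiMe3)2, THF, −78 °C; then PhNTf2, −78 to 0 °C
Reagents that add atoms: N-phenylbis(trifluoromethanesulfonimide), O=S(=O)(N(c1ccccc1)S(=O)(=O)C(F)(F)F)C(F)(F)F
Why: deprotonation is possible only at C4, and O-sulfonylation of the trienolate (enol triflate formation) fixes the C4=C5 double bond.

Step 4
Reactants: 5 eucarvone enol triflate
Product: 6 trienal
Conditions: Pd(OAc)2 (5 mol %), 1,3-bis(diphenylphosphino)propane (5 mol %), CO (1 atm), Et3SiH, Et3N, DMF, 70 °C
Reagents that add atoms: carbon monoxide, [C-]#[O+]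
Why: palladium-catalysed reductive carbonylation (formylation) of an enol triflate (oxidative addition, CO insertion, hydride transfer from the silane) should give the enal C4=C5–C6H=O without touching the triene.

Step 5
Reactants: 6 trienal; 7 allyl acetoacetate
Product: 9 bicyclic keto ester, via Michael adduct 8 (not isolated)
Conditions: 9-amino-9-deoxy-epi-quinidine or 9-amino-9-deoxy-epi-quinine (20 mol %, using the pseudo-enantiomer that gives 9), 2-fluorobenzoic acid (40 mol %), toluene, 25 °C, then 50 °C
Reagents that add atoms: none
Why: Proposed new method: the primary amine condenses with the α-branched enal to an iminium ion, the enol of 7 adds at C4 (C4–C9 bond), the enamine is protonated at C5, and the methyl ketone, as its enamine, closes onto C6 and dehydrates (C6–C7 bond), a Michael/aldol-condensation (Robinson-type, formal 3+3) cascade. The closest known reaction types are the amine-catalysed asymmetric Michael/aldol cyclohexenone annulation of β-keto esters with enals and primary-amine iminium activation of α-branched enals; their use on a cyclic trienal is the untested part. Ring S closes by a 6-(enolexo)-exo-trig aldol step through C7, because closure through C9 or C5 would give four-membered rings. C4 is set by the catalyst, which shields one face of the iminium ion; C5 is set by protonation of the enamine anti to the new C4 substituent, which gives the cis ring fusion needed in step 8; C9 is a β-keto ester centre and stays a mixture. Attack at C4 rather than at the formyl carbon is secured by iminium activation, and the ring-A diene is cross-conjugated to the iminium ion and offers no vinylogous site. The step also needs the C5 hydrogen not to drift into conjugation with the diene, which the mild acid co-catalyst and moderate temperature are meant to secure.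

Step 6
Reactants: 9 bicyclic keto ester
Product: 11 cis-fused dienone, via keto acid 10 (not isolated)
Conditions: Pd(PPh3)4 (3 mol %), morpholine, THF, 25 °C, then 45 °C
Reagents that add atoms: none
Why: Tsuji–Trost-type deallylation by zerovalent palladium (morpholine as allyl acceptor) and loss of CO2 from the β-keto acid on gentle warming should remove the activating ester under neutral conditions, leaving C9 as the CH2 that step 8 deprotonates.

Step 7
Reactants: 11 cis-fused dienone
Product: 12 vinyl epoxide
Conditions: m-CPBA (1.05 equiv), NaHCO3, CH2Cl2, −20 °C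
Reagents that add atoms: m-chloroperbenzoic acid, OOC(=O)c1cccc(Cl)c1
Why: Prilezhaev epoxidation should take the most electron-rich, trisubstituted C10=C11 alkene on its convex face (that of H-5, anti to the C5–C6 bond), setting C10 and C11 with the oxygen on the side opposite to C9.

Step 8
Reactants: 12 vinyl epoxide
Product: 13 tricyclic hydroxy enone
Conditions: LiN(i-Pr)2 (1.2 equiv), THF, −78 °C; then 0 °C; aq. NH4Cl
Reagents that add atoms: none
Why: Proposed new method: kinetic deprotonation at C9 (α′) gives the cross-conjugated lithium enolate, whose carbon attacks the proximal tertiary epoxide carbon C10 axially and anti to oxygen in a 4-exo-tet closure (C9–C10 bond), setting C9, C10 (inversion) and C11 (retention) as in the target, while O-alkylation would need a bridgehead enol ether and 5-endo attack at C11 is stereoelectronically disfavoured; the closest known reaction type is the carbanion epoxynitrile cyclisation, which gives cyclobutanes with quaternary carbons by 4-exo opening of epoxides.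

Step 9
Reactants: 13 tricyclic hydroxy enone; 14 isovaleryl chloride
Product: 15 C11 isovalerate
Conditions: pyridine, 4-(dimethylamino)pyridine (cat.), CH2Cl2, 0 to 25 °C
Reagents that add atoms: none
Why: nucleophile-catalysed acylation of the only hydroxyl group; no stereocentre is touched.

Step 10
Reactants: 15 C11 isovalerate
Product: 16 tertiary allylic alcohol
Conditions: CeCl3, MeLi, THF, −78 °C; aq. NH4Cl
Reagents that add atoms: methyllithium, [Li]C
Why: the organocerium reagent should add 1,2 to the enone carbonyl C8 from the face of the C4 bridge (away from the C10 methyl) much faster than to the hindered ester; the new carbinol centre is destroyed in step 11.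

Step 11
Reactants: 16 tertiary allylic alcohol
Product: 17 transposed enone
Conditions: pyridinium chlorochromate ([C5H5NH][CrO3Cl]), 4 Å molecular sieves, CH2Cl2, 25 °C
Reagents that add atoms: pyridinium chlorochromate, [O-][Cr](=O)(=O)Cl.c1cc[nH+]cc1
Why: Babler–Dauben oxidative transposition: the tertiary allylic chromate ester undergoes a [3,3] shift to C6 and is oxidised there, which puts the carbonyl on C6 and leaves the new methyl on the C7=C8 double bond.

Step 12
Reactants: 17 transposed enone
Product: 18 cis-1,2-diol
Conditions: OsO4 (5 mol %), N-methylmorpholine N-oxide, acetone/H2O, 25 °C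
Reagents that add atoms: osmium tetroxide, O=[Os](=O)(=O)=O; N-methylmorpholine N-oxide, C[N+]1([O-])CCOCC1; water, O
Why: Upjohn dihydroxylation should pick the cis-disubstituted C1=C2 alkene over the hindered, electron-poor enone and add both oxygens syn on the face anti to the allylic C11 ester oxygen, which sets C2 as in the target and C1 for inversion.

Step 13
Reactants: 18 cis-1,2-diol
Product: 20 cyclic sulfate, via cyclic sulfite 19 (not isolated)
Conditions: SOCl2, Et3N, CH2Cl2, 0 °C; then RuCl3 (1 mol %), NaIO4, MeCN/H2O, 0 °C
Reagents that add atoms: thionyl chloride, O=S(Cl)Cl; sodium periodate, [Na+].[O-]I(=O)(=O)=O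
Why: cyclic sulfite formation and oxidation by ruthenium tetroxide (the standard cyclic sulfate synthesis) turn the diol into a 1,2-dielectrophile without changing a stereocentre.

Step 14
Reactants: 20 cyclic sulfate; 21 angelic acid
Product: 23 target diester CNP0151972.1, via cesium alkyl sulfate 22 (not isolated)
Conditions: Cs2CO3, DMF, 45 °C; then H2SO4 (cat.), H2O, THF, 25 °C
Reagents that add atoms: none
Why: the carboxylate should open the cyclic sulfate by SN2 at C1 (C2 is neopentyl) with inversion, installing the angelate without activating the acid (no Z to E isomerisation), and acid hydrolysis of the sulfate monoester by S–O cleavage frees the C2 hydroxyl with retention.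

**Compound list**

1 | (R)-(−)-carvone | CC1=CC[C@H](CC1=O)C(C)=C | starting material
2 | carvone hydrobromide, (5R)-5-(2-bromopropan-2-yl)-2-methylcyclohex-2-en-1-one | CC1=CC[C@H](CC1=O)C(C)(C)Br | intermediate
3 | car-3-en-2-one, 3,7,7-trimethylbicyclo[4.1.0]hept-3-en-2-one (cis-fused cyclopropane) | CC1=CC[C@H]2C(C)(C)[C@H]2C1=O | intermediate (not isolated)
4 | eucarvone, 2,6,6-trimethylcyclohepta-2,4-dien-1-one (achiral) | CC1=CC=CC(C)(C)CC1=O | intermediate
5 | eucarvone enol triflate, 3,3,7-trimethylcyclohepta-1,4,6-trien-1-yl trifluoromethanesulfonate | CC1=CC=CC(C)(C)C=C1OS(=O)(=O)C(F)(F)F | intermediate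
6 | trienal, 3,3,7-trimethylcyclohepta-1,4,6-triene-1-carbaldehyde | CC1=CC=CC(C)(C)C=C1C=O | intermediate
7 | allyl acetoacetate (allyl 3-oxobutanoate) | CC(=O)CC(=O)OCC=C | starting material
8 | Michael adduct, allyl 3-oxo-2-(7-formyl-2,2,6-trimethylcyclohepta-3,5-dien-1-yl)butanoate; formyl group and keto ester arm cis, C4 and C5 as in the target, C9 epimers | C1=CC(C)(C)[C@@H](C(C(=O)OCC=C)C(C)=O)[C@@H](C=O)C(C)=C1 | intermediate (not isolated)
9 | bicyclic keto ester, allyl 5,9,9-trimethyl-2-oxo-2,4a,9,9a-tetrahydro-1H-benzo[7]annulene-1-carboxylate; cis ring fusion (H-4a and H-9a cis), ester carbon epimeric | C1=CC(C)(C)[C@H]2C(C(=O)OCC=C)C(=O)C=C[C@H]2C(C)=C1 | intermediate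
10 | keto acid, the free 1-carboxylic acid of 9 | C1=CC(C)(C)[C@H]2C(C(=O)O)C(=O)C=C[C@H]2C(C)=C1 | intermediate (not isolated)
11 | cis-fused dienone, (4aR,9aS)-5,9,9-trimethyl-1,4a,9,9a-tetrahydro-2H-benzo[7]annulen-2-one | C1=CC(C)(C)[C@H]2CC(=O)C=C[C@H]2C(C)=C1 | intermediate
12 | vinyl epoxide, the 5,6-epoxide of 11 (C10–C11 in plan labels) with the oxygen on the face of H-4a | C1=CC(C)(C)[C@H]2CC(=O)C=C[C@H]2[C@]3(C)O[C@H]13 | intermediate
13 | tricyclic hydroxy enone: cyclobutane C4–C5–C10–C9 closed, C8 ketone with C6=C7 alkene, C1=C2 alkene, C11–OH; C4, C5, C9, C10, C11 configured as in the target | C1=CC(C)(C)[C@@H]2[C@H]3C=CC(=O)[C@@H]2[C@@]3(C)[C@@H]1O | intermediate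
14 | isovaleryl chloride (3-methylbutanoyl chloride) | CC(C)CC(=O)Cl | starting material
15 | C11 isovalerate of 13 | C1=CC(C)(C)[C@@H]2[C@H]3C=CC(=O)[C@@H]2[C@@]3(C)[C@@H]1OC(=O)CC(C)C | intermediate
16 | tertiary allylic alcohol: C8 carries methyl (on the side of the C4 bridge) and hydroxyl, C6=C7 alkene | C1=CC(C)(C)[C@@H]2[C@H]3C=C[C@](C)(O)[C@@H]2[C@@]3(C)[C@@H]1OC(=O)CC(C)C | intermediate
17 | transposed enone: C6 ketone, C7=C8(CH3), C1=C2 alkene, C11 isovalerate; ring stereocentres as in the target | C1=CC(C)(C)[C@@H]2[C@H]3C(=O)C=C(C)[C@@H]2[C@@]3(C)[C@@H]1OC(=O)CC(C)C | intermediate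
18 | cis-1,2-diol: C1–OH and C2–OH both on the face anti to C11–O (C2 as in the target, C1 epimeric to it) | O[C@H]1[C@@H](O)C(C)(C)[C@@H]2[C@H]3C(=O)C=C(C)[C@@H]2[C@@]3(C)[C@@H]1OC(=O)CC(C)C | intermediate
19 | cyclic sulfite of diol 18 (sulfur epimers) | O=S1O[C@H]2[C@@H](O1)C(C)(C)[C@@H]3[C@H]4C(=O)C=C(C)[C@@H]3[C@@]4(C)[C@@H]2OC(=O)CC(C)C | intermediate (not isolated)
20 | cyclic sulfate of diol 18 | O=S1(=O)O[C@H]2[C@@H](O1)C(C)(C)[C@@H]3[C@H]4C(=O)C=C(C)[C@@H]3[C@@]4(C)[C@@H]2OC(=O)CC(C)C | intermediate
21 | angelic acid, (Z)-2-methylbut-2-enoic acid | C/C=C(/C)C(=O)O | starting material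
22 | cesium alkyl sulfate: C1 angelate (inverted, as in the target), C2–OSO3Cs, C11 isovalerate | C/C=C(/C)C(=O)O[C@@H]1[C@@H](OS(=O)(=O)[O-])C(C)(C)[C@@H]2[C@H]3C(=O)C=C(C)[C@@H]2[C@@]3(C)[C@@H]1OC(=O)CC(C)C.[Cs+] | intermediate (not isolated)
23 | target diester CNP0151972.1: C11 isovalerate, C1 angelate, C2 hydroxyl; in plan labels 1R,2S,4S,5R,9R,10R,11S | C/C=C(/C)C(=O)O[C@@H]1[C@@H](O)C(C)(C)[C@@H]2[C@H]3C(=O)C=C(C)[C@@H]2[C@@]3(C)[C@@H]1OC(=O)CC(C)C | target

**Step count and risks**

Total: 14 steps. Longest linear sequence: 14 steps (1 to 23); compounds 7, 14 and 21 are bought and enter directly.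

Steps most likely to fail:

1. Step 5 (proposed new method). What may go wrong: weak facial discrimination by the amine on the α-branched iminium ion, sluggish addition at C4 next to the gem-dimethyl carbon, or drift of the C5 hydrogen into conjugation with the ring-A diene during the cascade. Fallback: it sets out from 6 and 7. The classical achiral amine-catalysed Robinson-type annulation (pyrrolidine, acetic acid, toluene, 50 °C) should give racemic keto ester F2 through racemic Michael adduct F1. Deallylative decarboxylation as in step 6 (Pd(PPh3)4, morpholine) should give racemic dienone F4 through racemic keto acid F3. A Shi epoxidation (fructose-derived ketone, KHSO5, K2CO3, MeCN/dimethoxymethane/H2O, 0 °C) run to about half conversion then serves as a kinetic resolution: the ketone enantiomer is chosen so that its dioxirane matches the convex face of the wanted dienone enantiomer. The route is rejoined at epoxide 12 after separation from the unreacted dienone.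

2. Step 8 (proposed new method). What may go wrong: proton transfer from C5 to the enolate followed by eliminative opening of the epoxide, or failure of substitution at the tertiary epoxide carbon so that the enolate is simply recovered. Fallback: it sets out from 12. Kinetic enolisation and silylation (LiN(i-Pr)2, Me3SiCl, THF, −78 °C) should give the cross-conjugated silyl enol ether F5. A Lewis acid (Me3SiOTf, catalytic, CH2Cl2, −78 °C) then opens the epoxide at its tertiary carbon with carbocation character, a Mukaiyama-type alkylation of a silyl enol ether by an epoxide, giving silyl ether F6. Aqueous acid work-up returns alcohol 13.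

3. Step 14. What may go wrong: participation of the neighbouring C11 isovalerate carbonyl in the displacement at C1, which scrambles the acyl groups instead of letting angelate attack, or slow substitution on the hindered face. Fallback: it sets out from diol 18 and avoids substitution at C1. Selective oxidation of the less hindered C1 hydroxyl (TEMPO catalytic, PhI(OAc)2, CH2Cl2) should give hydroxy ketone F7. A hydroxyl-directed Saksena–Evans reduction (Me4NBH(OAc)3, MeCN/AcOH, −20 °C) delivers hydride from the side of the C2 oxygen and should give the trans-diol F8. A Yamaguchi-type esterification of the C1 hydroxyl (21, 2,4,6-trichlorobenzoyl chloride, Et3N, then F8, toluene, 80 °C, no DMAP) reaches 23.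

**Further compounds**

F1 | step 5 | racemic Michael adduct (racemate of 8) | C1=CC(C)(C)[C@@H](C(C(=O)OCC=C)C(C)=O)[C@@H](C=O)C(C)=C1.C1=CC(C)(C)[C@H](C(C(=O)OCC=C)C(C)=O)[C@H](C=O)C(C)=C1
F2 | step 5 | racemic bicyclic keto ester (racemate of 9) | C1=CC(C)(C)[C@H]2C(C(=O)OCC=C)C(=O)C=C[C@H]2C(C)=C1.C1=CC(C)(C)[C@@H]2C(C(=O)OCC=C)C(=O)C=C[C@@H]2C(C)=C1
F3 | step 5 | racemic keto acid (racemate of 10) | C1=CC(C)(C)[C@H]2C(C(=O)O)C(=O)C=C[C@H]2C(C)=C1.C1=CC(C)(C)[C@@H]2C(C(=O)O)C(=O)C=C[C@@H]2C(C)=C1
F4 | step 5 | racemic cis-fused dienone (racemate of 11) | C1=CC(C)(C)[C@H]2CC(=O)C=C[C@H]2C(C)=C1.C1=CC(C)(C)[C@@H]2CC(=O)C=C[C@@H]2C(C)=C1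
F5 | step 8 | cross-conjugated trimethylsilyl enol ether of 12 | C1=CC(C)(C)[C@H]2C=C(O[Si](C)(C)C)C=C[C@H]2[C@]3(C)O[C@H]13
F6 | step 8 | C11 trimethylsilyl ether of 13 | C1=CC(C)(C)[C@@H]2[C@H]3C=CC(=O)[C@@H]2[C@@]3(C)[C@@H]1O[Si](C)(C)C
F7 | step 14 | hydroxy ketone: C1 ketone, C2–OH, C11 isovalerate | O=C1[C@@H](O)C(C)(C)[C@@H]2[C@H]3C(=O)C=C(C)[C@@H]2[C@@]3(C)[C@@H]1OC(=O)CC(C)C
F8 | step 14 | trans-1,2-diol with C1–OH configured as in the target, C11 isovalerate | O[C@@H]1[C@@H](O)C(C)(C)[C@@H]2[C@H]3C(=O)C=C(C)[C@@H]2[C@@]3(C)[C@@H]1OC(=O)CC(C)C
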